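**Plan**
- Retrosynthesis: the hydroxyquinone goes back to an 11,12,14-trimethoxyarene, the C1–O bond is cut (allylic oxidation next to C10=C20), the C6=C7 enol lactone goes back to a 7-acetoxy-19,6β-lactone, and then the C9–C20 bond is cut and C9 is returned to C10, giving a 20-iodoabietane.
- Enabling feature: in the seven-membered ring B (C5–C6–C7–C8–C9–C20–C10) the methine C20 lies between the aryl carbon C9 and C10, so ring B is a six-membered abietane ring into which the angular carbon has slipped; a 1,2-shift of C9 from C10 to an electron-poor C20 creates it.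
- Forward: rings A and C and the C4 carboxyl come from podocarpic acid; ring C is completed first (C13 isopropyl, C11 and C14 oxygen), C20 is iodinated from the C19 alcohol, the C19 acid is closed onto C6 through the 6-bromo-7-ketone, ring B is then enlarged from six to seven, and the C1 oxygen, the enol lactone and the quinone follow.
- Stereochemistry: C4 and C5 are those of podocarpic acid and are never touched; C10 ceases to be a stereocentre in the shift; C1 is set by axial hydride delivery to a C1 ketone.

Key step: step 12

Remark: abietane numbering is kept throughout (icetexane = 9(10→20)abeo-abietane); the C7 alcohol of step 10 is drawn as the expected 7β epimer, and either epimer would serve because C7 becomes trigonal in step 15.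

**Step 1**
Reactants: 1 podocarpic acid; 2 propan-2-ol
Product: 3 12-hydroxyabieta-8,11,13-trien-19-oic acid (lambertic acid)
Conditions: BF3·OEt2, i-PrOH (excess), 1,2-dichloroethane, 70 °C
Reagents that add atoms: none
Why: Friedel–Crafts alkylation of the phenol should go ortho to the hydroxyl at the open C13, because C11 is shielded by C1 and the angular methyl and the para carbon C9 is substituted, while the hindered axial acid stays free.

**Step 2**
Reactants: 3 12-hydroxyabieta-8,11,13-trien-19-oic acid
Product: 4 11,12-dioxoabieta-8,13-dien-19-oic acid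
Conditions: (PhSeO)2O, THF, 50 °C
Reagents that add atoms: benzeneseleninic anhydride, O=[Se](O[Se](=O)c1ccccc1)c1ccccc1
Why: Barton ortho-oxidation of phenols with benzeneseleninic anhydride delivers oxygen intramolecularly to the only free ortho carbon, C11, and should stop at the ortho-quinone as it does with other hindered diterpenoid phenols.

**Step 3**
Reactants: 4 11,12-dioxoabieta-8,13-dien-19-oic acid
Product: 5 11,12,14-triacetoxyabieta-8,11,13-trien-19-oic acid
Conditions: Ac2O, H2SO4 (cat.), 0 °C → rt; aq. work-up
Reagents that add atoms: acetic anhydride, CC(=O)OC(C)=O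
Why: Thiele–Winter acetoxylation, in which acetate adds in conjugate fashion to C14, the only unsubstituted quinone carbon and β to the C12 carbonyl, before enolisation and acetylation, should give the 1,2,4-triacetoxy pattern.

**Step 4**
Reactants: 5 11,12,14-triacetoxyabieta-8,11,13-trien-19-oic acid
Product: 7 methyl 11,12,14-trimethoxyabieta-8,11,13-trien-19-oate, via triol acid 6 (not isolated)
Conditions: K2CO3, MeOH, N2, rt; then Me2SO4, K2CO3, acetone, reflux
Reagents that add atoms: dimethyl sulfate, COS(=O)(=O)OC
Why: Base-catalysed methanolysis frees the air-sensitive hydroxyhydroquinone under nitrogen and Williamson O-methylation with dimethyl sulfate then caps the three phenols and the carboxylate in the same flask.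

**Step 5**
Reactants: 7 methyl 11,12,14-trimethoxyabieta-8,11,13-trien-19-oate
Product: 8 11,12,14-trimethoxyabieta-8,11,13-trien-19-ol
Conditions: LiAlH4, THF, reflux
Reagents that add atoms: none
Why: Hydride reduction of the hindered axial ester to the neopentyl primary alcohol is standard and leaves the aryl methyl ethers alone.

**Step 6**
Reactants: 8 11,12,14-trimethoxyabieta-8,11,13-trien-19-ol
Product: 10 20-iodo-11,12,14-trimethoxyabieta-8,11,13-trien-19-ol, via C19 hypoiodite 9 (not isolated)
Conditions: PhI(OAc)2, I2, CH2Cl2, hν (tungsten lamp), rt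
Reagents that add atoms: iodine, II
Why: Hypoiodite reaction under Suárez conditions: photolysis of the O–I bond gives the C19 alkoxy radical, which sits 1,3-diaxial to the C20 methyl and can reach only its hydrogens in a near-linear seven-membered transition state (1,6-hydrogen transfer), and the resulting neopentyl radical is trapped by iodine far faster than it can rearrange, the neopentyl iodide then resisting closure to the cyclic ether.

**Step 7**
Reactants: 10 20-iodo-11,12,14-trimethoxyabieta-8,11,13-trien-19-ol
Product: 11 20-iodo-11,12,14-trimethoxyabieta-8,11,13-trien-19-oic acid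
Conditions: CrO3, H2SO4, H2O, acetone, 0 °C
Reagents that add atoms: water, O
Why: Jones oxidation converts the primary neopentyl alcohol into the acid within minutes at 0 °C, conditions that aryl methyl ethers and a neopentyl iodide, which can neither be displaced nor eliminated, should tolerate.

**Step 8**
Reactants: 11 20-iodo-11,12,14-trimethoxyabieta-8,11,13-trien-19-oic acid
Product: 12 20-iodo-11,12,14-trimethoxy-7-oxoabieta-8,11,13-trien-19-oic acid
Conditions: DDQ, AcOH/H2O, rt
Reagents that add atoms: water, O
Why: DDQ benzylic oxidation in aqueous acetic acid proceeds by hydride abstraction from C7, the benzylic carbon para to the C12 and ortho to the C14 methoxy group, capture by water and a second oxidation, whereas the isopropyl methine is held in the ring plane by its two ortho neighbours and is not activated.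

**Step 9**
Reactants: 12 20-iodo-11,12,14-trimethoxy-7-oxoabieta-8,11,13-trien-19-oic acid
Product: 14 20-iodo-11,12,14-trimethoxy-7-oxoabieta-8,11,13-trien-19,6β-olide, via 6α-bromo ketone 13 (not isolated)
Conditions: PhNMe3Br3, THF, 0 °C → rt; then NaHCO3, DMF, rt
Reagents that add atoms: none
Why: α-Bromination of the aryl ketone from the open α face followed by intramolecular SN2 displacement (5-exo-tet) by the β-axial C19 carboxylate inverts C6 and sets the 6β C–O bond of the γ-lactone, the classical lactonisation of 6α-bromo-7-oxopodocarpates, while the neopentyl iodide is inert to substitution.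

**Step 10**
Reactants: 14 20-iodo-11,12,14-trimethoxy-7-oxoabieta-8,11,13-trien-19,6β-olide
Product: 15 7β-hydroxy-20-iodo-11,12,14-trimethoxyabieta-8,11,13-trien-19,6β-olide
Conditions: NaBH4, MeOH/THF, 0 °C
Reagents that add atoms: none
Why: NaBH4 reduces the α-acyloxy aryl ketone but neither the γ-lactone nor the iodide, and hydride should enter anti to the axial C6–O bond from the α face (polar Felkin–Anh control) to give mainly the 7β-alcohol, whose configuration is erased in step 15.

**Step 11**
Reactants: 15 7β-hydroxy-20-iodo-11,12,14-trimethoxyabieta-8,11,13-trien-19,6β-olide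
Product: 16 7β-acetoxy-20-iodo-11,12,14-trimethoxyabieta-8,11,13-trien-19,6β-olide
Conditions: Ac2O, pyridine, 4-(dimethylamino)pyridine (cat.), rt
Reagents that add atoms: acetic anhydride, CC(=O)OC(C)=O
Why: Acylation under nucleophilic catalysis masks the benzylic hydroxyl, which lies on the same face as C20 and could otherwise capture the cation of the next step as a 7,20-ether.

**Step 12**
Reactants: 16 7β-acetoxy-20-iodo-11,12,14-trimethoxyabieta-8,11,13-trien-19,6β-olide
Product: 17 7β-acetoxy-11,12,14-trimethoxyicetexa-8,11,13,10(20)-tetraen-19,6β-olide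
Conditions: AgOSO2CF3, 2,6-di-tert-butyl-4-methylpyridine, CH2Cl2, 0 °C → rt, dark
Reagents that add atoms: none
Why: Silver pulls iodide from the neopentyl C20 while the electron-rich ring C assists from the rear: C9, ortho to the C11 methoxy group, bridges C10 and C20 in a phenonium ion that opens at the tertiary C10, so the C10–C9 bond is traded for C9–C20, ring B grows from six to seven members and loss of H20 leaves the C10=C20 alkene. The closest known reaction type is the neophyl-type Wagner–Meerwein 1,2-aryl shift by which C20-activated abietanes are converted into icetexanes. No ring is closed in the usual sense: the three-membered phenonium ring forms by 3-exo-tet ipso attack and opens again, and the seven-membered ring arises by ring expansion. No stereocentre is made, since C10 becomes trigonal and C4, C5, C6 and C7 are not touched. The step needs aryl instead of alkyl migration, which arene participation at a primary centre secures, and proton loss toward C20 instead of C1 or C5, which the benzylic acidity of H20, conjugation of the new alkene with the arene and the deactivation of H5 by the C6 oxygen should favour. Tying C19 to C6 as the γ-lactone turns its carbonyl oxygen away from C20 and C10, so that it cannot capture either cationic centre as a free acid or a methyl ester could, and the hindered pyridine removes the acid that would ionise the C7 acetate.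

**Step 13**
Reactants: 17 7β-acetoxy-11,12,14-trimethoxyicetexa-8,11,13,10(20)-tetraen-19,6β-olide
Product: 18 7β-acetoxy-1α-hydroxy-11,12,14-trimethoxyicetexa-8,11,13,10(20)-tetraen-19,6β-olide
Conditions: SeO2 (cat.), t-BuOOH, CH2Cl2, rt
Reagents that add atoms: tert-butyl hydroperoxide, CC(C)(C)OO (terminal oxygen source); selenium dioxide, O=[Se]=O (oxygen relay)
Why: SeO2-catalysed allylic hydroxylation (ene reaction then [2,3]-sigmatropic shift) oxidises the allylic position on the more substituted alkene carbon, CH2 (C1) before CH (C5), and restores the C10=C20 bond, the axial 1α-alcohol being expected from abstraction of the axial hydrogen.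

**Step 14**
Reactants: 18 7β-acetoxy-1α-hydroxy-11,12,14-trimethoxyicetexa-8,11,13,10(20)-tetraen-19,6β-olide
Product: 19 7β-acetoxy-11,12,14-trimethoxy-1-oxoicetexa-8,11,13,10(20)-tetraen-19,6β-olide
Conditions: Dess–Martin periodinane, CH2Cl2, rt
Reagents that add atoms: none
Why: Dess–Martin oxidation of the allylic alcohol to the enone is mild enough for the benzylic acetate and removes the C1 stereocentre so that it can be reset from the other face.

**Step 15**
Reactants: 19 7β-acetoxy-11,12,14-trimethoxy-1-oxoicetexa-8,11,13,10(20)-tetraen-19,6β-olide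
Product: 20 11,12,14-trimethoxy-1-oxoicetexa-6,8,11,13,10(20)-pentaen-19,6-olide
Conditions: TsOH·H2O (cat.), toluene, 80 °C
Reagents that add atoms: none
Why: Acid-catalysed E1 elimination: the C7 acetate ionises to a benzylic cation stabilised by the para C12 and ortho C14 methoxy groups whose only β-hydrogen is H6, so the C6=C7 enol lactone is the only alkene that can form, while the C1 ketone keeps the C10=C20 bond from being protonated.

**Step 16**
Reactants: 20 11,12,14-trimethoxy-1-oxoicetexa-6,8,11,13,10(20)-pentaen-19,6-olide
Product: 21 1β-hydroxy-11,12,14-trimethoxyicetexa-6,8,11,13,10(20)-pentaen-19,6-olide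
Conditions: NaBH4, CeCl3·7H2O, MeOH, −78 °C
Reagents that add atoms: none
Why: Luche reduction gives clean 1,2-reduction of the enone with axial hydride delivery on the α face of the ring A chair, which places the new C1 hydroxyl equatorial (1β, cis to the lactone bridge), and at −78 °C the enol lactone should not be touched.

**Step 17**
Reactants: 21 1β-hydroxy-11,12,14-trimethoxyicetexa-6,8,11,13,10(20)-pentaen-19,6-olide
Product: 22 1β-hydroxy-12-methoxy-11,14-dioxoicetexa-6,8,12,10(20)-tetraen-19,6-olide
Conditions: (NH4)2Ce(NO3)6, MeCN/H2O, 0 °C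
Reagents that add atoms: water, O
Why: Oxidative demethylation with (NH4)2Ce(NO3)6 converts the para-related C11 and C14 methoxy carbons into the quinone carbonyls and keeps the C12 methoxy group, the usual outcome for 1,2,4-trimethoxyarenes.

**Step 18**
Reactants: 22 1β-hydroxy-12-methoxy-11,14-dioxoicetexa-6,8,12,10(20)-tetraen-19,6-olide
Product: 23 target
Conditions: BCl3, CH2Cl2, −78 °C; aq. NaHCO3 work-up
Reagents that add atoms: none
Why: Lewis-acid ether cleavage: BCl3 chelated between the C11 carbonyl and the neighbouring methoxy oxygen removes the methyl group of this vinylogous ester at −78 °C, and the C1 allylic alcohol, whose ionisation is disfavoured by the electron-poor quinone, and the enol lactone should survive the short exposure.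

**Compound list**
1 | podocarpic acid | C[C@]12CCC[C@](C)(C(=O)O)[C@@H]1CCc1ccc(O)cc12 | starting material
2 | propan-2-ol | CC(C)O | starting material
3 | 12-hydroxyabieta-8,11,13-trien-19-oic acid (lambertic acid) | C[C@]12CCC[C@](C)(C(=O)O)[C@@H]1CCc1cc(C(C)C)c(O)cc12 | intermediate
4 | 11,12-dioxoabieta-8,13-dien-19-oic acid | C[C@]12CCC[C@](C)(C(=O)O)[C@@H]1CCC1=C2C(=O)C(=O)C(C(C)C)=C1 | intermediate
5 | 11,12,14-triacetoxyabieta-8,11,13-trien-19-oic acid | C[C@]12CCC[C@](C)(C(=O)O)[C@@H]1CCc1c(OC(C)=O)c(C(C)C)c(OC(C)=O)c(OC(C)=O)c12 | intermediate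
6 | 11,12,14-trihydroxyabieta-8,11,13-trien-19-oic acid (triol acid, not isolated) | C[C@]12CCC[C@](C)(C(=O)O)[C@@H]1CCc1c(O)c(C(C)C)c(O)c(O)c12 | intermediate
7 | methyl 11,12,14-trimethoxyabieta-8,11,13-trien-19-oate | C[C@]12CCC[C@](C)(C(=O)OC)[C@@H]1CCc1c(OC)c(C(C)C)c(OC)c(OC)c12 | intermediate
8 | 11,12,14-trimethoxyabieta-8,11,13-trien-19-ol | C[C@]12CCC[C@](C)(CO)[C@@H]1CCc1c(OC)c(C(C)C)c(OC)c(OC)c12 | intermediate
9 | 19-iodooxy-11,12,14-trimethoxyabieta-8,11,13-triene (C19 hypoiodite, not isolated) | C[C@]12CCC[C@](C)(COI)[C@@H]1CCc1c(OC)c(C(C)C)c(OC)c(OC)c12 | intermediate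
10 | 20-iodo-11,12,14-trimethoxyabieta-8,11,13-trien-19-ol | IC[C@]12CCC[C@](C)(CO)[C@@H]1CCc1c(OC)c(C(C)C)c(OC)c(OC)c12 | intermediate
11 | 20-iodo-11,12,14-trimethoxyabieta-8,11,13-trien-19-oic acid | IC[C@]12CCC[C@](C)(C(=O)O)[C@@H]1CCc1c(OC)c(C(C)C)c(OC)c(OC)c12 | intermediate
12 | 20-iodo-11,12,14-trimethoxy-7-oxoabieta-8,11,13-trien-19-oic acid | IC[C@]12CCC[C@](C)(C(=O)O)[C@@H]1CC(=O)c1c(OC)c(C(C)C)c(OC)c(OC)c12 | intermediate
13 | 6α-bromo-20-iodo-11,12,14-trimethoxy-7-oxoabieta-8,11,13-trien-19-oic acid (6α-bromo ketone, not isolated) | IC[C@]12CCC[C@](C)(C(=O)O)[C@@H]1[C@@H](Br)C(=O)c1c(OC)c(C(C)C)c(OC)c(OC)c12 | intermediate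
14 | 20-iodo-11,12,14-trimethoxy-7-oxoabieta-8,11,13-trien-19,6β-olide | IC[C@]12CCC[C@]3(C)C(=O)O[C@H](C(=O)c4c(OC)c(C(C)C)c(OC)c(OC)c42)[C@H]13 | intermediate
15 | 7β-hydroxy-20-iodo-11,12,14-trimethoxyabieta-8,11,13-trien-19,6β-olide | IC[C@]12CCC[C@]3(C)C(=O)O[C@H]([C@H](O)c4c(OC)c(C(C)C)c(OC)c(OC)c42)[C@H]13 | intermediate
16 | 7β-acetoxy-20-iodo-11,12,14-trimethoxyabieta-8,11,13-trien-19,6β-olide | IC[C@]12CCC[C@]3(C)C(=O)O[C@H]([C@H](OC(C)=O)c4c(OC)c(C(C)C)c(OC)c(OC)c42)[C@H]13 | intermediate
17 | 7β-acetoxy-11,12,14-trimethoxyicetexa-8,11,13,10(20)-tetraen-19,6β-olide | CC(C)c1c(OC)c(OC)c2C=C3CCC[C@]4(C)C(=O)O[C@H]([C@H](OC(C)=O)c2c1OC)[C@H]34 | intermediate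
18 | 7β-acetoxy-1α-hydroxy-11,12,14-trimethoxyicetexa-8,11,13,10(20)-tetraen-19,6β-olide | CC(C)c1c(OC)c(OC)c2C=C3[C@@H](O)CC[C@]4(C)C(=O)O[C@H]([C@H](OC(C)=O)c2c1OC)[C@H]34 | intermediate
19 | 7β-acetoxy-11,12,14-trimethoxy-1-oxoicetexa-8,11,13,10(20)-tetraen-19,6β-olide | CC(C)c1c(OC)c(OC)c2C=C3C(=O)CC[C@]4(C)C(=O)O[C@H]([C@H](OC(C)=O)c2c1OC)[C@H]34 | intermediate
20 | 11,12,14-trimethoxy-1-oxoicetexa-6,8,11,13,10(20)-pentaen-19,6-olide | CC(C)c1c(OC)c(OC)c2C=C3C(=O)CC[C@]4(C)C(=O)OC(=Cc2c1OC)[C@H]34 | intermediate
21 | 1β-hydroxy-11,12,14-trimethoxyicetexa-6,8,11,13,10(20)-pentaen-19,6-olide | CC(C)c1c(OC)c(OC)c2C=C3[C@H](O)CC[C@]4(C)C(=O)OC(=Cc2c1OC)[C@H]34 | intermediate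
22 | 1β-hydroxy-12-methoxy-11,14-dioxoicetexa-6,8,12,10(20)-tetraen-19,6-olide | CC(C)C1=C(OC)C(=O)C2=C(C=C3OC(=O)[C@@]4(C)CC[C@@H](O)C(=C2)[C@@H]34)C1=O | intermediate
23 | target | CC(C)C1=C(O)C(=O)C2=C(C=C3OC(=O)[C@@]4(C)CC[C@@H](O)C(=C2)[C@@H]34)C1=O | target

**Total step count:** 18. **Longest linear sequence:** 18 steps from podocarpic acid.

**Steps most likely to fail**

Step 6. The C19 alkoxy radical may lose formaldehyde by β-scission, may abstract an axial ring hydrogen at C2 or C6 instead of one at C20, or the iodide may be oxidised further and close to the cyclic 19,20-ether. The fallback replaces the oxygen radical by an amidyl radical, which cannot fragment. It sets out from 7. Aminolysis of the ester with the aluminium amide made from AlMe3 and NH4Cl (toluene, 80 °C) should give 11,12,14-trimethoxyabieta-8,11,13-trien-19-amide F1. N-Iodination and photolysis (PhI(OAc)2, I2, CH2Cl2, hν), the amide version of the remote iodination, should give 20-iodo-11,12,14-trimethoxyabieta-8,11,13-trien-19-amide F2; work-up without base should keep the neopentyl iodide from closing onto the amide oxygen. Nitrosative deamination of the hindered primary amide (tert-butyl nitrite, AcOH, 40 °C) then gives the acid 11, where the route is rejoined; steps 5 and 7 are no longer needed.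

Step 12. Proton loss from the C10 cation may go toward C1 and leave an unconjugated alkene, or ionisation at the crowded neopentyl carbon may be slow enough for the C7 acetate to be lost first. The fallback makes the shift homolytic and sets the alkene afterwards. It sets out from 16. Slow addition of (Me3Si)3SiH and azobis(isobutyronitrile) in toluene at 110 °C should generate the C20 radical, which undergoes the neophyl 1,2-aryl shift to the tertiary C10 radical and is reduced to 7β-acetoxy-11,12,14-trimethoxyicetexa-8,11,13-trien-19,6β-olide F3 (both C10 epimers). DDQ in dry 1,4-dioxane should then abstract hydride from the benzylic C20, ortho to the C11 methoxy group; the only β-hydrogen of that cation is H10, so dehydrogenation can only give C10=C20, and the route is rejoined at 17.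

Step 3. Under acid the ortho-quinone may tautomerise to the C7 quinone methide and be acetoxylated in the side chain, or acetate may fail to add at the hindered C14. The fallback brings in the C14 oxygen by aromatic substitution and sets out from 4. Reduction with Na2S2O4 gives 11,12-dihydroxyabieta-8,11,13-trien-19-oic acid F4, which is methylated without isolation (Me2SO4, K2CO3, acetone, reflux) to methyl 11,12-dimethoxyabieta-8,11,13-trien-19-oate F5. Bromination of the last free ring carbon, para to the C11 methoxy group (N-bromosuccinimide, MeCN, rt), should give methyl 14-bromo-11,12-dimethoxyabieta-8,11,13-trien-19-oate F6. Ullmann-type methoxylation (NaOMe, CuBr, DMF/MeOH, 110 °C) then gives 7, where the route is rejoined.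

**Further compounds**
F1 | step 6 | 11,12,14-trimethoxyabieta-8,11,13-trien-19-amide | C[C@]12CCC[C@](C)(C(N)=O)[C@@H]1CCc1c(OC)c(C(C)C)c(OC)c(OC)c12
F2 | step 6 | 20-iodo-11,12,14-trimethoxyabieta-8,11,13-trien-19-amide | IC[C@]12CCC[C@](C)(C(N)=O)[C@@H]1CCc1c(OC)c(C(C)C)c(OC)c(OC)c12
F3 | step 12 | 7β-acetoxy-11,12,14-trimethoxyicetexa-8,11,13-trien-19,6β-olide (C10 epimers) | CC(C)c1c(OC)c(OC)c2CC3CCC[C@]4(C)C(=O)O[C@H]([C@H](OC(C)=O)c2c1OC)[C@H]34
F4 | step 3 | 11,12-dihydroxyabieta-8,11,13-trien-19-oic acid | C[C@]12CCC[C@](C)(C(=O)O)[C@@H]1CCc1cc(C(C)C)c(O)c(O)c12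
F5 | step 3 | methyl 11,12-dimethoxyabieta-8,11,13-trien-19-oate | C[C@]12CCC[C@](C)(C(=O)OC)[C@@H]1CCc1cc(C(C)C)c(OC)c(OC)c12
F6 | step 3 | methyl 14-bromo-11,12-dimethoxyabieta-8,11,13-trien-19-oate | C[C@]12CCC[C@](C)(C(=O)OC)[C@@H]1CCc1c(Br)c(C(C)C)c(OC)c(OC)c12
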